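Remark on numbering: labdane numbering is used throughout (C1–C10 decalin, C11–C16 side chain, C17 on C8, C18/C19 on C4, C20 on C10); α is the face opposite to C20.
Remark on step 14: the sense of induction of the zirconium bis-hydroxamate epoxidation is assumed to follow the facial model for 3-substituted but-3-en-1-ols; the ligand enantiomer that leads to the (13S)-epoxide is meant and is written as (R,R).
Remark on 3: it is used as the mixture of epimers at the methylated carbon, because this centre is planarised again in step 2.

## Structural features

The target is a 9,13-epoxylabdan-15,16-olide. A trans-decalin (rings A and B) carries at C9 a spiro tetrahydrofuran (ring C: O, C9, C11, C12, C13), which is spiro-fused at C13 to a γ-lactone (ring D: C13, C14, C15, O, C16). There are six stereocentres: C8, C9 and C10 are contiguous, C9 and C10 are fully substituted, C7 (equatorial 7β-OH) and C5 (5α-H) flank the C6 ketone, and C13 is insulated from the decalin by the ether oxygen and two CH2 groups, so only a reagent can control it. At C9 the oxygen is axial (α) and the carbon chain equatorial (β), which is the reverse of what a carbon nucleophile adding to a C9 ketone anti to C20 would give. Fragile elements are the α-ketol (C7 epimerisation, 6/7 ketol transposition, C5 epimerisation), the β-alkoxy lactone (base can open the C13–O bond by retro-oxa-Michael reaction and scramble C13) and the two tertiary ether carbons under strong acid. The real difficulty lies in the C8–C9–C10 triad with its two quaternary carbons and in the remote centre C13. Ring B, with C17 on C8, the oxygen at C9 and the C5 stereocentre, maps onto the ring of (R)-carvone, and the isopropenyl carbon is C4; the key step exploits this by adding one hydrogen atom to the isopropenyl group and joining C4 to C3 of an acryloyl group on C10, which closes ring A. A check of the descriptors confirms that (R)-carvone supplies the 5α-hydrogen and that the C10 methyl must be cis to the isopropenyl group; 6 and 7 as drawn below satisfy both, so they need no change.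

## Logic of the disconnections

27 ⇒ 26 ⇒ 23. The C7–O bond is cut last; 27 and 26 differ only at C7, and 26 comes from 23 by oxidation of its C6 enol derivative. This keeps the α-ketol, the most sensitive motif, out of all earlier intermediates. The forward steps must enolise C6 towards C7 and not C5, must not form the lactone enolate (which would open C13–O), and must end with oxygen equatorial at C7. Because an electrophile reaches C7 from the α face, an equilibration 26 → 27 is planned.

23 ⇒ 21. No skeletal bond is cut; the C15 and C6 carbonyl groups are taken back to alcohols. The lactone can then be closed by oxidation of a 1,4-diol, and C6 stays inert during the carbanion chemistry before it. The demand is that the unhindered C15–OH is oxidised before the neopentyl C16–OH, so that the carbonyl ends up at C15.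

21 ⇒ 18 (through 19 and 20). The C13–O bond of ring C and the C16–O bond are cut. The decalin cannot control C13, but an epoxide across C13/C16 made under catalyst control and opened by O9 with inversion fixes it. Both spiro rings collapse to an open-chain alkene diol. The forward step needs face-selective oxygen transfer directed by C15–OH and 5-exo attack of the hindered 9α-OH at the tertiary epoxide carbon.

18 ⇒ 16 + 17. C11–C12 is cut. 17 contains C12–C16 in the right oxidation pattern, and its doubly deprotonated form is an allyl anion with two equivalent CH2 termini, so no regioisomer can form; a plain allyl nucleophile would leave C14–C16 still to be added. The demands are SN2 attack at the neopentyl-type C11 of 16 and a masked 6β-oxygen, because a free axial alkoxide at C6 could reach C11 across ring B.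

16 ⇒ 15 ⇒ 13 + 14. The C9–O bond of the oxirane and then C9=C11 are cut. A carbon nucleophile would add to a C9 ketone anti to C20 and give the wrong epimer. Going through the exocyclic alkene and letting the oxidant come from the α face gives the 9α-oxygen, and the later nucleophile enters at C11 without touching C9. The demand is methylenation of a ketone flanked by a quaternary and a tertiary carbon.

13 ⇒ 12 ⇒ 11 ⇒ 10 ⇒ 9. The C6–O bond and the C8–H bond are disconnected. If C9 were methylenated while C7=C8 is still present, the resulting 1,3-diene would be epoxidised preferentially at the trisubstituted ring alkene, and a C9 oxirane next to C7=C8 would invite allylic (SN2′) opening. The enone of 9 is therefore used first: γ-oxidation at C6 gives 10, and reduction of C7=C8 gives 11, in which C8 is α to the C9 carbonyl and settles as the equatorial 8α-methyl epimer. C8 then needs no directed hydrogenation. The demand is reduction of the C6 carbonyl of 11 with the C9 carbonyl untouched.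

9 ⇒ 8 ⇒ 7. The C1 carbonyl is put back, because it is what activates C2=C3 for the ring closure. The forward steps must remove the saturated C1 carbonyl beside the C9 enone carbonyl and without nucleophilic base, which would cleave a 2,2-disubstituted 1,3-diketone.

7 ⇒ 6. C3–C4 is cut; this is the key disconnection. Ring A opens to an isopropenyl group on C5 and an acryloyl group on C10, both on the intact carvone ring. The forward step must make a tertiary radical at C4 selectively and close 6-endo; the ring fusion is already fixed by C5 and C10. 6 is kept unchanged as the precursor; the improvements concern its preparation and the sequence after 7.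

6 ⇒ 5 ⇒ 3 + 4, and 3 ⇒ 1 + 2. C10–C1 and C10–C20 are cut. Two successive enolate reactions on 1 build the quaternary C10. Introducing the methyl first and the three-carbon unit second, anti to the isopropenyl group, places the methyl cis and the acyl group trans to it. The demands are 1,2-addition to 4 and a cold quench, because the aldolate of a quaternary β-hydroxy ketone can revert.

## Other disconnections considered

Alternative 1: The two lactone C–O bonds at C15 are cut, which leads back to the spiro cyclobutanone A1. In the forward step m-CPBA with Sc(OTf)3 and a chiral N,N′-dioxide ligand would insert oxygen between C15 and one of the two CH2 groups and give the silyl-protected target A2.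
- In its favour: the lactone and the C13 configuration are made in one late, catalyst-controlled step. On this point it is the equal of steps 14 and 15 of the chosen plan and is shorter by one oxidation.
- Against it: the two migrating CH2 groups differ only through the ether oxygen versus a CH2 group at the spiro carbon, a small difference for the catalyst to read in a molecule that is already chiral. The Lewis acid and peracid must also spare the C6 ketone, and the α-ketol needs a silyl group that is then removed.
- Comparison: it says nothing about how rings A and B and the C8–C9–C10 triad are built, so it complements the chosen plan and does not replace it. Mechanistically it relies on catalyst recognition of a weak difference, whereas the chosen plan uses a hydroxyl-directed oxygen transfer whose geometry does not depend on the remote substituents.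

Alternative 2: C5–C10 and C8–C9 are cut, which leads back to the triene A3 with a siloxy diene and an alkylidene furanone. Heating or Me2AlCl would close rings A and B at once to the adduct A4.
- In its favour: two rings, two bonds and both quaternary carbons C9 and C10 in one step from an open chain. In bond and ring count per step it is clearly the better of the two plans.
- Against it: the dienophile is tetrasubstituted and two adjacent quaternary centres must form, so the cycloaddition should be slow and Me2AlCl would threaten the silyl enol ether. The only stereocentre of A3 is C13, whose two CH2 arms are nearly alike, so it can hardly select the face of the dienophile. A4 also needs more repair than 7: an 11-oxo group next to C9–O has to be removed without cleaving that bond, C8 has to be epimerised, and the C7 enol ether gives a 7-ketone whereas the target has the ketone at C6.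
- Comparison: the chosen plan makes only one ring in its key step, but it takes C5 from the chiral pool and fixes C10 before the ring closure, so its stereochemical outcome does not depend on a transition-state preference.

Alternative 3: C9–C10 is cut, which leads back to the N-acyloxyphthalimide A5 with a trimethylcyclohexenyl ketone. Visible light, Ru(bpy)3(PF6)2 and Hantzsch ester would release the C9 α-alkoxy radical, which closes ring B 6-endo to A6.
- In its favour: it is convergent, ring A comes from a cheap achiral cyclohexene, and A6 is identical with 23, so its end game equals steps 16 and 17 of the chosen plan. In convergence it is the better plan.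
- Against it: the radical must attack a fully substituted β-carbon and create the C9–C10 bond between two quaternary centres, which is much slower than attack on an unsubstituted vinyl ketone terminus. C9 and C10 are set only by the preference of the cyclisation transition state under the influence of C8, and C8 and C13 must already be correct in A5.
- Comparison: both plans use a radical conjugate addition to an enone. The chosen plan places the radical closure early on a small molecule with all ring-fusion centres fixed beforehand. Alternative 3 places it late and asks it to set two quaternary centres, so it gains in convergence and loses in predictability.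

Key step: step 4

## Route

Step 1
Reactants: 1 (R)-(−)-carvone; 2 iodomethane
Product: 3 trans-6-methylcarvone, (5R,6S)-2,6-dimethyl-5-(prop-1-en-2-yl)cyclohex-2-en-1-one (accompanied by its 6-epimer)
Conditions: LiN(iPr)2, THF, −78 °C; MeI, −78 → 0 °C
Reagents that add atoms: iodomethane 2, CI
Why: Kinetic α′-deprotonation of the enone and SN2 methylation of the lithium enolate (enolate alkylation) should put the methyl group on the future C10, mainly trans to the isopropenyl group; the ratio is immaterial because step 2 planarises this carbon.

Step 2
Reactants: 3 trans-6-methylcarvone; 4 acrolein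
Product: 5 (5S,6R)-6-(1-hydroxyprop-2-en-1-yl)-2,6-dimethyl-5-(prop-1-en-2-yl)cyclohex-2-en-1-one (methyl cis and hydroxyallyl trans to isopropenyl; carbinol centre as a mixture)
Conditions: LiN(iPr)2, THF, −78 °C; acrolein, −78 °C; AcOH, −78 °C
Reagents that add atoms: acrolein 4, C=CC=O
Why: Aldol addition (1,2-addition) of the tetrasubstituted lithium enolate to the aldehyde; the neighbouring isopropenyl group is pseudoaxial in the enolate and shields one face, so the aldehyde should enter anti to it and fix the quaternary C10 with the methyl cis to isopropenyl. The cold acidic quench prevents retro-aldol reversal.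

Step 3
Reactants: 5 aldol adduct
Product: 6 (5S,6R)-6-acryloyl-2,6-dimethyl-5-(prop-1-en-2-yl)cyclohex-2-en-1-one (methyl cis to isopropenyl)
Conditions: Dess–Martin periodinane, NaHCO3, CH2Cl2, 0 → 25 °C
Reagents that add atoms: none
Why: Dess–Martin oxidation of the secondary allylic alcohol under buffered, non-basic conditions; both carbinol epimers converge on one vinyl ketone, and the quaternary carbon between the two carbonyl groups cannot epimerise.

Step 4
Reactants: 6 6-acryloyl-6-methylcarvone
Product: 7 4,4,8,10-tetramethyl-trans-decal-7-ene-1,9-dione (5α-H, 10β-CH3)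
Conditions: Fe(acac)3 (0.3 equiv), PhSiH3 (2.5 equiv), EtOH/(CH2OH)2 5:1, 0.01 M, degassed, 60 °C
Reagents that add atoms: none
Why: Fe(acac)3 and PhSiH3 in ethanol form an iron hydride that transfers a hydrogen atom to the CH2 terminus of the electron-rich 1,1-disubstituted isopropenyl group (Markovnikov metal-hydride hydrogen-atom transfer) and leaves the tertiary C4 radical. This nucleophilic radical adds to the unsubstituted β-carbon C3 of the vinyl ketone on C10 in a polarity-matched Giese addition; the α-keto radical at C2 is reduced by divalent iron to the enolate and protonated by ethanol, which returns trivalent iron. The closest known reaction type is the iron-mediated reductive olefin–enone coupling in its intramolecular form, which is documented for 6-endo closures that create quaternary carbons. Ring A closes in the 6-endo-trig mode, with C2 and C3 both inside the new ring; the 5-exo alternative would need attack at the α-carbon C2 and would leave a primary radical, so it is disfavoured electronically and sterically. No stereocentre is created: C4 becomes the gem-dimethyl carbon, C2 and C3 are CH2, and the trans ring fusion follows from the fixed centres C5 and C10, whose isopropenyl and acryloyl groups are trans and both equatorial in the closing chair. The step needs hydrogen-atom transfer to the isopropenyl group in the presence of two enone C=C bonds; this is secured because transfer to electron-poor conjugated alkenes is much slower and because the C4 radical cannot reach C7=C8 through a strain-free ring. High dilution keeps intermolecular addition to the vinyl ketone in check.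

Step 5
Reactants: 7 decalin-1,9-dione
Product: 8 C1 p-toluenesulfonylhydrazone of 7 (C9 enone carbonyl free; C=N geometry not controlled)
Conditions: TsNHNH2 (1.05 equiv), PPTS (cat.), EtOH, 50 °C
Reagents that add atoms: p-toluenesulfonyl hydrazide, Cc1ccc(cc1)S(=O)(=O)NN
Why: Hydrazone condensation should occur at the saturated C1 ketone, which is far more electrophilic than the conjugated, α-methylated C9 carbonyl next to the quaternary carbon; mildly acidic conditions avoid retro-Claisen cleavage of the 1,3-diketone.

Step 6
Reactants: 8 C1 tosylhydrazone
Product: 9 4,4,8,10-tetramethyl-trans-decal-7-en-9-one (5α-H, 10β-CH3)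
Conditions: catecholborane, CHCl3, 0 °C; NaOAc·3H2O, 60 °C
Reagents that add atoms: none
Why: Hydroboration of the C=N bond, acetate-induced loss of sulfinate and extrusion of N2 from the diazene give the CH2 group (tosylhydrazone reduction, a mild variant of the Wolff–Kishner reduction); the s-trans ring enone is not reduced by catecholborane under these conditions.

Step 7
Reactants: 9 decal-7-en-9-one
Product: 10 4,4,8,10-tetramethyl-trans-decal-7-ene-6,9-dione (5α-H, 10β-CH3)
Conditions: Pd(OH)2/C (5 mol %), tBuOOH (5 equiv), K2CO3 (0.25 equiv), CH2Cl2, 4 → 25 °C
Reagents that add atoms: tert-butyl hydroperoxide, CC(C)(C)OO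
Why: Radical γ-oxidation (allylic oxidation) of an enone to the ene-1,4-dione by tert-butylperoxy radicals; C6 is the only ring CH2 allylic to C7=C8 because C9 and C10 carry no hydrogen.

Step 8
Reactants: 10 ene-6,9-dione
Product: 11 4,4,8α,10β-tetramethyl-trans-decalin-6,9-dione (5α-H, 8β-H)
Conditions: Zn dust, AcOH, 25 °C; then NaOMe (0.1 equiv), MeOH, 25 °C
Reagents that add atoms: none
Why: Zinc reduction of the ene-dione C=C bond (dissolving-metal reduction); the new centre C8 is α to the C9 carbonyl and is equilibrated by base to the equatorial 8α-methyl epimer, since the axial epimer would be syn-diaxial to C20. C5 stays trans-fused for the same thermodynamic reason.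

Step 9
Reactants: 11 decalin-6,9-dione
Product: 12 6β-hydroxy-4,4,8α,10β-tetramethyl-trans-decalin-9-one
Conditions: Li[HB(sec-Bu)3] (1.1 equiv), THF, −78 °C
Reagents that add atoms: none
Why: Bulky borohydride reduction should select the C6 carbonyl, because the C9 carbonyl lies between the quaternary C10 and the methyl-bearing C8; hydride enters from the α face (the β face is closed by the axial C19 and C20 methyls) and gives the 6β-alcohol, a temporary centre that is oxidised again in step 15.

Step 10
Reactants: 12 6β-hydroxy-9-ketone
Product: 13 6β-triethylsilyloxy-4,4,8α,10β-tetramethyl-trans-decalin-9-one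
Conditions: Et3SiOTf, 2,6-lutidine, CH2Cl2, −78 → 0 °C
Reagents that add atoms: triethylsilyl triflate, CC[Si](CC)(CC)OS(=O)(=O)C(F)(F)F
Why: Silyl ether formation with the reactive triflate, which can silylate the hindered axial alcohol; the ether prevents the axial 6β-alkoxide from attacking C11 across ring B in step 13.

Step 11
Reactants: 13 silyloxy ketone; 14 methyltriphenylphosphonium bromide
Product: 15 9-methylene-6β-triethylsilyloxy-4,4,8α,10β-tetramethyl-trans-decalin
Conditions: Ph3PCH3Br (4 equiv), KOtBu (4 equiv), toluene, 100 °C
Reagents that add atoms: methyltriphenylphosphonium bromide 14, C[P+](c1ccccc1)(c1ccccc1)c1ccccc1.[Br-]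
Why: Wittig methylenation under the forcing conditions used for hindered ketones; C8 can only equilibrate to the stable 8α-methyl epimer before olefination and is configurationally fixed afterwards.

Step 12
Reactants: 15 exocyclic alkene
Product: 16 9α,11-epoxide of 15 (spiro-oxirane, oxygen on the α face, C11 β)
Conditions: m-CPBA, NaHCO3, CH2Cl2, 0 °C
Reagents that add atoms: m-chloroperoxybenzoic acid, OOC(=O)c1cccc(Cl)c1
Why: Prilezhaev epoxidation; the peracid should approach the exocyclic alkene from the α face, because the β face is flanked by the axial C20 methyl and the axial 8β-hydrogen on the adjacent carbons. This sets C9 with the oxygen α; the buffer protects the acid-labile oxirane.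

Step 13
Reactants: 16 9α,11-epoxide; 17 3-methylbut-3-en-1-ol
Product: 18 6β-triethylsilyloxy-labd-13(16)-ene-9α,15-diol
Conditions: 17 (4 equiv), nBuLi (8 equiv), TMEDA, Et2O/hexane, 0 → 25 °C; then 16, THF, 0 → 45 °C
Reagents that add atoms: 3-methylbut-3-en-1-ol 17, CC(=C)CCO
Why: SN2 opening of the epoxide at the primary C11 by the allyllithium–alkoxide dianion of 17; the 2-substituted allyl anion has two equivalent CH2 termini, so only one constitution can form. The C9–O bond is not broken, so the 9α-oxygen is retained.

Step 14
Reactants: 18 alkene diol
Product: 21 (13R)-9α,13-epoxylabdane-6β,15,16-triol, via epoxy diol 19 (not isolated), via silyl spiro ether 20 (not isolated)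
Conditions: Zr(OtBu)4 (5 mol %), (R,R)-bis-hydroxamic acid ligand (6 mol %), cumene hydroperoxide (1.5 equiv), DMPU, 4 Å MS, toluene, 0 °C; then CSA (0.2 equiv), CH2Cl2, 0 °C; then MeOH, 25 °C
Reagents that add atoms: cumene hydroperoxide, CC(C)(OO)c1ccccc1
Why: Hydroxyl-directed catalytic asymmetric epoxidation of a 3-substituted homoallylic alcohol sets C13 as the (13S)-epoxide under catalyst control, independent of the remote decalin. Acid then lets the 9α-hydroxyl open the oxirane 5-exo at the tertiary C13 with inversion, giving the (13R) spiro ether; only O9 can reach C13 through a five-membered ring. Acidic methanol finally removes the silyl ether.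

Step 15
Reactants: 21 spiro ether triol
Product: 23 (13R)-9α,13-epoxy-6-oxolabdan-15,16-olide, via hydroxy lactone 22 (not isolated)
Conditions: PhI(OAc)2 (2.5 equiv), TEMPO (0.2 equiv), CH2Cl2, 25 °C; then Dess–Martin periodinane, NaHCO3, 25 °C
Reagents that add atoms: none
Why: The oxoammonium oxidant selects the unhindered C15 primary alcohol over the neopentyl C16–OH; the hydroxy aldehyde closes to the lactol and is oxidised to the 15,16-olide (oxidative lactonisation of a 1,4-diol). Dess–Martin oxidation then converts the hindered 6β-alcohol into the ketone.

Step 16
Reactants: 23 keto lactone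
Product: 26 (13R)-9α,13-epoxy-7α-hydroxy-6-oxolabdan-15,16-olide, via silyl enol ether 24 (not isolated), via silyloxy ketone 25 (not isolated)
Conditions: Me3SiOTf, Et3N, CH2Cl2, 0 °C; then m-CPBA, NaHCO3, hexane/CH2Cl2, −20 °C; then citric acid, MeOH/H2O, 25 °C
Reagents that add atoms: m-chloroperoxybenzoic acid, OOC(=O)c1cccc(Cl)c1
Why: Rubottom oxidation; soft enolisation silylates the ketone towards C7 (an enol ether towards C5 would clash with the C4 methyls, and the lactone is not silylated under these conditions). The peracid should attack the enol ether from the α face, because the β face is closed by C19 and C20, which gives the axial 7α-hydroxy ketone after silyl migration and cleavage.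

Step 17
Reactants: 26 7α-hydroxy ketone
Product: 27 (13R)-9α,13-epoxy-7β-hydroxy-6-oxolabdan-15,16-olide (target CNP0291402.1)
Conditions: Et3N, MeOH, 45 °C
Reagents that add atoms: none
Why: Base-mediated epimerisation of the α-ketol through its enediol should end at the equatorial 7β-hydroxyl, which is trans to the 8α-methyl and free of the 1,3-diaxial oxygen–oxygen repulsion with O9 that the axial epimer suffers in a protic solvent. The amine is too weak to form the lactone enolate, so the C13–O bond and C13 are not at risk.

## Compound list

1 | (R)-(−)-carvone | CC1=CC[C@H](CC1=O)C(C)=C | starting material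
2 | iodomethane | CI | starting material
3 | trans-6-methylcarvone, (5R,6S)-2,6-dimethyl-5-(prop-1-en-2-yl)cyclohex-2-en-1-one | CC1=CC[C@@H](C(C)=C)[C@H](C)C1=O | intermediate
4 | acrolein | C=CC=O | starting material
5 | (5S,6R)-6-(1-hydroxyprop-2-en-1-yl)-2,6-dimethyl-5-(prop-1-en-2-yl)cyclohex-2-en-1-one (carbinol centre mixed) | CC1=CC[C@@H](C(C)=C)[C@](C)(C(O)C=C)C1=O | intermediate
6 | (5S,6R)-6-acryloyl-2,6-dimethyl-5-(prop-1-en-2-yl)cyclohex-2-en-1-one | CC1=CC[C@@H](C(C)=C)[C@](C)(C(=O)C=C)C1=O | intermediate
7 | 4,4,8,10-tetramethyl-trans-decal-7-ene-1,9-dione (5α-H, 10β-CH3) | CC1=CC[C@H]2C(C)(C)CCC(=O)[C@]2(C)C1=O | intermediate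
8 | C1 p-toluenesulfonylhydrazone of 7 | CC1=CC[C@H]2C(C)(C)CCC(=NNS(=O)(=O)c3ccc(C)cc3)[C@]2(C)C1=O | intermediate
9 | 4,4,8,10-tetramethyl-trans-decal-7-en-9-one | CC1=CC[C@H]2C(C)(C)CCC[C@]2(C)C1=O | intermediate
10 | 4,4,8,10-tetramethyl-trans-decal-7-ene-6,9-dione | CC1=CC(=O)[C@H]2C(C)(C)CCC[C@]2(C)C1=O | intermediate
11 | 4,4,8α,10β-tetramethyl-trans-decalin-6,9-dione | C[C@@H]1CC(=O)[C@H]2C(C)(C)CCC[C@]2(C)C1=O | intermediate
12 | 6β-hydroxy-4,4,8α,10β-tetramethyl-trans-decalin-9-one | C[C@@H]1C[C@@H](O)[C@H]2C(C)(C)CCC[C@]2(C)C1=O | intermediate
13 | 6β-triethylsilyloxy-4,4,8α,10β-tetramethyl-trans-decalin-9-one | C[C@@H]1C[C@@H](O[Si](CC)(CC)CC)[C@H]2C(C)(C)CCC[C@]2(C)C1=O | intermediate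
14 | methyltriphenylphosphonium bromide | C[P+](c1ccccc1)(c1ccccc1)c1ccccc1.[Br-] | starting material
15 | 9-methylene-6β-triethylsilyloxy-4,4,8α,10β-tetramethyl-trans-decalin | C[C@@H]1C[C@@H](O[Si](CC)(CC)CC)[C@H]2C(C)(C)CCC[C@]2(C)C1=C | intermediate
16 | 9α,11-epoxide of 15 | C[C@@H]1C[C@@H](O[Si](CC)(CC)CC)[C@H]2C(C)(C)CCC[C@]2(C)[C@@]13CO3 | intermediate
17 | 3-methylbut-3-en-1-ol | CC(=C)CCO | starting material
18 | 6β-triethylsilyloxy-labd-13(16)-ene-9α,15-diol | C[C@@H]1C[C@@H](O[Si](CC)(CC)CC)[C@H]2C(C)(C)CCC[C@]2(C)[C@@]1(O)CCC(=C)CCO | intermediate
19 | (13S)-13,16-epoxy-6β-triethylsilyloxy-labdane-9α,15-diol | C[C@@H]1C[C@@H](O[Si](CC)(CC)CC)[C@H]2C(C)(C)CCC[C@]2(C)[C@@]1(O)CC[C@@]3(CO3)CCO | intermediate (not isolated)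
20 | (13R)-9α,13-epoxy-6β-triethylsilyloxy-labdane-15,16-diol | C[C@@H]1C[C@@H](O[Si](CC)(CC)CC)[C@H]2C(C)(C)CCC[C@]2(C)[C@@]12CC[C@](CO)(CCO)O2 | intermediate (not isolated)
21 | (13R)-9α,13-epoxylabdane-6β,15,16-triol | C[C@@H]1C[C@@H](O)[C@H]2C(C)(C)CCC[C@]2(C)[C@@]12CC[C@](CO)(CCO)O2 | intermediate
22 | (13R)-9α,13-epoxy-6β-hydroxylabdan-15,16-olide | C[C@@H]1C[C@@H](O)[C@H]2C(C)(C)CCC[C@]2(C)[C@@]12CC[C@@]1(COC(=O)C1)O2 | intermediate (not isolated)
23 | (13R)-9α,13-epoxy-6-oxolabdan-15,16-olide | C[C@@H]1CC(=O)[C@H]2C(C)(C)CCC[C@]2(C)[C@@]12CC[C@@]1(COC(=O)C1)O2 | intermediate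
24 | 6-trimethylsilyloxy-6-ene (silyl enol ether) of 23 | C[C@@H]1C=C(O[Si](C)(C)C)[C@H]2C(C)(C)CCC[C@]2(C)[C@@]12CC[C@@]1(COC(=O)C1)O2 | intermediate (not isolated)
25 | 7α-trimethylsilyloxy derivative of 23 | C[C@@H]1[C@H](O[Si](C)(C)C)C(=O)[C@H]2C(C)(C)CCC[C@]2(C)[C@@]12CC[C@@]1(COC(=O)C1)O2 | intermediate (not isolated)
26 | (13R)-9α,13-epoxy-7α-hydroxy-6-oxolabdan-15,16-olide | C[C@@H]1[C@H](O)C(=O)[C@H]2C(C)(C)CCC[C@]2(C)[C@@]12CC[C@@]1(COC(=O)C1)O2 | intermediate
27 | (13R)-9α,13-epoxy-7β-hydroxy-6-oxolabdan-15,16-olide (CNP0291402.1) | C[C@@H]1[C@@H](O)C(=O)[C@H]2C(C)(C)CCC[C@]2(C)[C@@]12CC[C@@]1(COC(=O)C1)O2 | target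

## Step count and least certain steps

Total: 17 steps. Longest linear sequence: 17 steps from 1 (2, 4, 14 and 17 are commercial).

Step 4 (key step). The vinyl ketone may be reduced or oligomerised before the tertiary radical forms, because the iron hydride and the radical chain can also engage the most electron-poor alkene. Fallback from 6, returning at 7: HBr in AcOH at 0 °C should add to both the vinyl ketone and the isopropenyl group to give the dibromide 6-(3-bromopropanoyl)-5-(2-bromopropan-2-yl)-2,6-dimethylcyclohex-2-en-1-one F1. Et3N should re-form the vinyl ketone by β-elimination and leave the tertiary bromide F2. Slow addition of Bu3SnH with AIBN in benzene at 80 °C then generates the same C4 radical by halogen abstraction and closes ring A by the same 6-endo Giese addition to give 7.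

Step 5. Selectivity between the two carbonyl groups may be lost, the hydrazone nitrogen may close onto C9, or the 1,3-diketone may be cleaved by the nucleophile. Fallback from 7, returning at 9: KN(SiMe3)2 and PhNTf2 at −78 °C should give the C1 enol triflate F3, since the saturated ketone is deprotonated at C2 faster than the enone at its γ-position. Pd(OAc)2, PPh3, Bu3N and HCO2H in DMF reduce the triflate to the 1,7-dien-9-one F4. Hydrogenation with RhCl(PPh3)3 saturates only the disubstituted C1=C2 bond and gives 9.

Step 11. The ylide may fail to add to the very hindered carbonyl and merely enolise it. Fallback from 13, returning at 15: a Peterson olefination, in which Me3SiCH2Li with CeCl3 adds from the α face to give the β-hydroxysilane F5, and KH in THF eliminates silanolate to give 15.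

Step 13. Substitution at the neopentyl-type C11 may be slow, and the strongly basic dianion may isomerise the oxirane to an allylic alcohol. Fallback from 16, returning at 18: copper-catalysed opening with 2-methylallylmagnesium chloride (CuI cat., THF, −30 → 0 °C) gives the methallyl adduct F6. Metalation of its allylic methyl group with nBuLi/KOtBu and trapping with paraformaldehyde adds C15 and gives 18; the intermediate allyl anion again has two equivalent CH2 termini.

Step 14. Facial selectivity of oxygen transfer may be poor, because both the primary and the tertiary hydroxyl can bind zirconium, and the primary hydroxyl may compete in opening the oxirane. Fallback from 18, returning at 23, which replaces catalyst control by separation and recycling: m-CPBA epoxidation without a chiral catalyst would give 19 together with its (13R)-epimer F7. The acid and methanol treatment of step 14 would carry F7 through the epimeric silyl spiro ether F8 to the epimeric triol F9 beside 21. Step 15 would convert F9 through the epimeric hydroxy lactone F10 into the epimeric keto lactone F11 beside 23. After chromatographic separation, F11 is heated with DBU in toluene at 80 °C, which opens the C13–O bond by retro-oxa-Michael reaction to the hydroxy butenolide F12 and re-closes it to a mixture of 23 and F11 that is separated again.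

Step 17. The equilibrium may not lie far enough on the side of the equatorial epimer, or the ketol may transpose to the 7-oxo-6-hydroxy isomer. Fallback from 26, returning at 27: Mitsunobu inversion of the axial 7α-hydroxyl with 4-nitrobenzoic acid, PPh3 and diisopropyl azodicarboxylate gives the 7β-(4-nitrobenzoate) F13. K2CO3 in MeOH at 0 °C removes the ester to give 27, with a trace of acid on work-up to re-close any opened lactone.

## Further compounds

F1 | step 4 | 6-(3-bromopropanoyl)-5-(2-bromopropan-2-yl)-2,6-dimethylcyclohex-2-en-1-one | CC1=CC[C@@H](C(C)(C)Br)[C@](C)(C(=O)CCBr)C1=O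
F2 | step 4 | 6-acryloyl-5-(2-bromopropan-2-yl)-2,6-dimethylcyclohex-2-en-1-one | CC1=CC[C@@H](C(C)(C)Br)[C@](C)(C(=O)C=C)C1=O
F3 | step 5 | C1 enol triflate of 7 | CC1=CC[C@H]2C(C)(C)CC=C(OS(=O)(=O)C(F)(F)F)[C@]2(C)C1=O
F4 | step 5 | 4,4,8,10-tetramethyl-trans-decala-1,7-dien-9-one | CC1=CC[C@H]2C(C)(C)CC=C[C@]2(C)C1=O
F5 | step 11 | 9β-hydroxy-9α-(trimethylsilylmethyl) adduct of 13 | C[C@@H]1C[C@@H](O[Si](CC)(CC)CC)[C@H]2C(C)(C)CCC[C@]2(C)[C@]1(O)C[Si](C)(C)C
F6 | step 13 | methallyl adduct of 16 (9α-hydroxy, side chain CH2CH2C(CH3)=CH2) | C[C@@H]1C[C@@H](O[Si](CC)(CC)CC)[C@H]2C(C)(C)CCC[C@]2(C)[C@@]1(O)CCC(C)=C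
F7 | step 14 | (13R)-epimer of 19 | C[C@@H]1C[C@@H](O[Si](CC)(CC)CC)[C@H]2C(C)(C)CCC[C@]2(C)[C@@]1(O)CC[C@]3(CO3)CCO
F8 | step 14 | (13S)-epimer of 20 | C[C@@H]1C[C@@H](O[Si](CC)(CC)CC)[C@H]2C(C)(C)CCC[C@]2(C)[C@@]12CC[C@@](CO)(CCO)O2
F9 | step 14 | (13S)-epimer of 21 | C[C@@H]1C[C@@H](O)[C@H]2C(C)(C)CCC[C@]2(C)[C@@]12CC[C@@](CO)(CCO)O2
F10 | step 14 | (13S)-epimer of 22 | C[C@@H]1C[C@@H](O)[C@H]2C(C)(C)CCC[C@]2(C)[C@@]12CC[C@]1(COC(=O)C1)O2
F11 | step 14 | (13S)-epimer of 23 | C[C@@H]1CC(=O)[C@H]2C(C)(C)CCC[C@]2(C)[C@@]12CC[C@]1(COC(=O)C1)O2
F12 | step 14 | 9α-hydroxy-6-oxolabd-13-en-15,16-olide | C[C@@H]1CC(=O)[C@H]2C(C)(C)CCC[C@]2(C)[C@@]1(O)CCC3=CC(=O)OC3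
F13 | step 17 | 7β-(4-nitrobenzoyloxy) analogue of 27 | C[C@@H]1[C@@H](OC(=O)c3ccc(cc3)[N+](=O)[O-])C(=O)[C@H]2C(C)(C)CCC[C@]2(C)[C@@]12CC[C@@]1(COC(=O)C1)O2
A1 | alternative 1 | 7β-tert-butyldimethylsilyloxy-6-oxo-9α,13-epoxy decalin with a spiro cyclobutanone at C13 | C[C@@H]1[C@@H](O[Si](C)(C)C(C)(C)C)C(=O)[C@H]2C(C)(C)CCC[C@]2(C)[C@@]12CCC1(CC(=O)C1)O2
A2 | alternative 1 | 7-O-tert-butyldimethylsilyl ether of 27 | C[C@@H]1[C@@H](O[Si](C)(C)C(C)(C)C)C(=O)[C@H]2C(C)(C)CCC[C@]2(C)[C@@]12CC[C@@]1(COC(=O)C1)O2
A3 | alternative 2 | triene with (5E,7Z)-7-silyloxy diene and (Z)-alkylidene furanone spiro lactone | C/C=C(\O[Si](C)(C)C(C)(C)C)/C=C/C(C)(C)CCC/C(C)=C1\O[C@@]2(CC1=O)COC(=O)C2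
A4 | alternative 2 | 7-silyloxy-6-ene 11-oxo decalin spiro lactone (8β-methyl) | C[C@H]1C(O[Si](C)(C)C(C)(C)C)=C[C@H]2C(C)(C)CCC[C@]2(C)[C@@]12C(=O)C[C@@]1(COC(=O)C1)O2
A5 | alternative 3 | C9 N-acyloxyphthalimide with trimethylcyclohexenyl ketone (C9 unassigned) | C[C@H](CC(=O)C1=C(C)CCCC1(C)C)C4(C(=O)ON2C(=O)c3ccccc3C2=O)CC[C@@]5(COC(=O)C5)O4
A6 | alternative 3 | (13R)-9α,13-epoxy-6-oxolabdan-15,16-olide (identical with 23) | C[C@@H]1CC(=O)[C@H]2C(C)(C)CCC[C@]2(C)[C@@]12CC[C@@]1(COC(=O)C1)O2
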